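The route rests on disconnecting the C1–C8a bond, so that the cyclohexadiene ring of the 1,2-dihydronaphthalene closes last by a cationic Friedel–Crafts alkylation. The precursor is an acyclic Evans syn-aldol adduct: a C1 carbinol carrying the 3,4-dimethoxyphenyl ring, the C2 stereocentre, and an (E)-C3=C4 Stobbe alkene that holds the 3,4,5-trimethoxyphenyl ring cis to C2. Acid ionises C1 (cation stabilised by the para-methoxy group); the trimethoxyphenyl ring, whose two ortho carbons are equivalent and each para to a methoxy group, attacks to create C8a. One operation closes the ring and sets C1 trans to C2; hydride reduction then finishes the diol.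

Key step: step 4

Remark: the locants C1–C4, C4a and C8a are those of the dihydronaphthalene core of the target and are used for the corresponding atoms of all precursors.

Step 1
Reactants: 1 3,4,5-trimethoxybenzaldehyde; 2 dimethyl succinate
Product: 4 (3E)-3-(methoxycarbonyl)-4-(3,4,5-trimethoxyphenyl)but-3-enoic acid, via paraconate lactone 3 (not isolated)
Conditions: NaOMe (2 equiv), MeOH, reflux; then aq. HCl
Reagents that add atoms: none
Why: Stobbe condensation: the succinate enolate adds to the aldehyde, the alkoxide closes onto the distal ester to give 3, and E1cB opening places the carboxylate on the CH2 arm and gives the alkene with the aryl group trans to the retained ester, i.e. (E).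

Step 2
Reactants: 4 (3E)-3-(methoxycarbonyl)-4-(3,4,5-trimethoxyphenyl)but-3-enoic acid; 5 (4R)-4-benzyl-1,3-oxazolidin-2-one
Product: 7 methyl (2E)-2-{2-[(4R)-4-benzyl-2-oxo-1,3-oxazolidin-3-yl]-2-oxoethyl}-3-(3,4,5-trimethoxyphenyl)prop-2-enoate, via mixed pivalic anhydride 6 (not isolated)
Conditions: PivCl, Et3N, THF, −20 °C; then LiCl, 5, −20 °C → rt
Reagents that add atoms: none
Why: N-acylation of the oxazolidinone through the mixed anhydride under LiCl/Et3N activation, mild enough to leave the (E)-alkene and the acidic allylic CH2 group unchanged; no stereocentre is formed.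

Step 3
Reactants: 7 methyl (2E)-2-{2-[(4R)-4-benzyl-2-oxo-1,3-oxazolidin-3-yl]-2-oxoethyl}-3-(3,4,5-trimethoxyphenyl)prop-2-enoate; 8 3,4-dimethoxybenzaldehyde
Product: 11 methyl (2E,3R,4R)-3-{[(4R)-4-benzyl-2-oxo-1,3-oxazolidin-3-yl]carbonyl}-4-(3,4-dimethoxyphenyl)-4-hydroxy-2-(3,4,5-trimethoxybenzylidene)butanoate, via boron enolate 9 (not isolated), via boron aldolate 10 (not isolated)
Conditions: Bu2BOTf, iPr2NEt, CH2Cl2, −78 → 0 °C; then 8, −78 → 0 °C; pH 7 buffer, MeOH, 30% H2O2, 0 °C
Reagents that add atoms: none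
Why: Evans syn-aldol reaction: the (Z)-boron enolate 9 adds through a Zimmerman–Traxler chair on the enolate face remote from the benzyl group of the dipole-opposed (4R)-auxiliary, which sets C2 (3R in 11, the later 2S centre of the target), while the syn carbinol centre at C1 (4R) is erased in step 4.

Step 4
Reactants: 11 methyl (2E,3R,4R)-3-{[(4R)-4-benzyl-2-oxo-1,3-oxazolidin-3-yl]carbonyl}-4-(3,4-dimethoxyphenyl)-4-hydroxy-2-(3,4,5-trimethoxybenzylidene)butanoate
Product: 13 methyl (1R,2S)-2-{[(4R)-4-benzyl-2-oxo-1,3-oxazolidin-3-yl]carbonyl}-1-(3,4-dimethoxyphenyl)-6,7,8-trimethoxy-1,2-dihydronaphthalene-3-carboxylate, via benzylic cation 12 (not isolated)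
Conditions: TFA (10 equiv), CH2Cl2 (dilute), 0 °C → rt
Reagents that add atoms: none
Why: TFA ionises the benzylic carbinol of 11 to cation 12, which is stabilised by the para-methoxy group of the 3,4-dimethoxyphenyl ring, and the trimethoxyphenyl ring attacks it and rearomatises by proton loss. The closest known reaction type is the intramolecular Friedel–Crafts alkylation of benzylic alcohols that closes aryltetralin and aryldihydronaphthalene lignans, including α-(hydroxybenzyl) carbonyl substrates. The ring closes by C1–C8a bond formation in a 6-endo-trig mode with respect to the arene π bond, the (E)-C3=C4 alkene serving as the rigid part of the tether. The new stereocentre C1 is controlled by the existing C2 centre: in the half-chair transition state the aryl group on the planar cation stays anti to the bulky acyl-oxazolidinone on C2, which should give the 1,2-trans (1R,2S) product from either carbinol epimer. The step needs regioselectivity on the arene, secured by the local symmetry of the 3,4,5-trimethoxyphenyl ring whose two ortho carbons are equivalent and each para to a methoxy group, and chemoselectivity against attack on C3=C4, secured by the ester that makes this alkene electron-poor. It also needs ring closure to outrun loss of the C2 proton from 12, which the cis placement of the arene and C2 on the alkene favours by holding the nucleophile next to the cationic centre.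

Step 5
Reactants: 13 methyl (1R,2S)-2-{[(4R)-4-benzyl-2-oxo-1,3-oxazolidin-3-yl]carbonyl}-1-(3,4-dimethoxyphenyl)-6,7,8-trimethoxy-1,2-dihydronaphthalene-3-carboxylate
Product: 14 [(1R,2S)-1-(3,4-dimethoxyphenyl)-6,7,8-trimethoxy-1,2-dihydronaphthalene-2,3-diyl]dimethanol
Conditions: LiAlH4 (excess), THF, −10 → 0 °C; Na2SO4·10H2O quench
Reagents that add atoms: none
Why: LiAlH4 reduces the N-acyl oxazolidinone (exocyclic C–N cleavage) and the conjugated methyl ester by 1,2-hydride addition to the two primary alcohols; neither stereocentre is a reaction site, so the (1R,2S) configuration should be carried through.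

Compound list
1 | 3,4,5-trimethoxybenzaldehyde | COc1cc(C=O)cc(OC)c1OC | starting material
2 | dimethyl succinate | COC(=O)CCC(=O)OC | starting material
3 | methyl 5-oxo-2-(3,4,5-trimethoxyphenyl)oxolane-3-carboxylate (paraconate lactone, stereoisomer mixture, not isolated) | COC(=O)C1CC(=O)OC1c2cc(OC)c(OC)c(OC)c2 | intermediate
4 | (3E)-3-(methoxycarbonyl)-4-(3,4,5-trimethoxyphenyl)but-3-enoic acid | COC(=O)/C(CC(=O)O)=C/c1cc(OC)c(OC)c(OC)c1 | intermediate
5 | (4R)-4-benzyl-1,3-oxazolidin-2-one | O=C1N[C@H](Cc2ccccc2)CO1 | starting material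
6 | mixed anhydride of 4 with pivalic acid (not isolated) | COC(=O)/C(CC(=O)OC(=O)C(C)(C)C)=C/c1cc(OC)c(OC)c(OC)c1 | intermediate
7 | methyl (2E)-2-{2-[(4R)-4-benzyl-2-oxo-1,3-oxazolidin-3-yl]-2-oxoethyl}-3-(3,4,5-trimethoxyphenyl)prop-2-enoate | COC(=O)/C(CC(=O)N1[C@H](Cc2ccccc2)COC1=O)=C/c3cc(OC)c(OC)c(OC)c3 | intermediate
8 | 3,4-dimethoxybenzaldehyde | COc1ccc(C=O)cc1OC | starting material
9 | (Z)-dibutylboron enolate of 7 (not isolated) | COC(=O)/C(/C=C(\OB(CCCC)CCCC)N1[C@H](Cc2ccccc2)COC1=O)=C/c3cc(OC)c(OC)c(OC)c3 | intermediate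
10 | dibutylboron aldolate of 11 (not isolated) | COc1ccc(cc1OC)[C@H](OB(CCCC)CCCC)[C@H](C(=O)N2[C@H](Cc3ccccc3)COC2=O)/C(C(=O)OC)=C\c4cc(OC)c(OC)c(OC)c4 | intermediate
11 | methyl (2E,3R,4R)-3-{[(4R)-4-benzyl-2-oxo-1,3-oxazolidin-3-yl]carbonyl}-4-(3,4-dimethoxyphenyl)-4-hydroxy-2-(3,4,5-trimethoxybenzylidene)butanoate | COc1ccc(cc1OC)[C@H](O)[C@H](C(=O)N2[C@H](Cc3ccccc3)COC2=O)/C(C(=O)OC)=C\c4cc(OC)c(OC)c(OC)c4 | intermediate
12 | 3,4-dimethoxybenzylic cation derived from 11 by loss of hydroxide at C1 (not isolated) | COc1ccc(cc1OC)[CH+][C@H](C(=O)N2[C@H](Cc3ccccc3)COC2=O)/C(C(=O)OC)=C\c4cc(OC)c(OC)c(OC)c4 | intermediate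
13 | methyl (1R,2S)-2-{[(4R)-4-benzyl-2-oxo-1,3-oxazolidin-3-yl]carbonyl}-1-(3,4-dimethoxyphenyl)-6,7,8-trimethoxy-1,2-dihydronaphthalene-3-carboxylate | COc1ccc([C@@H]2c3c(cc(OC)c(OC)c3OC)C=C(C(=O)OC)[C@H]2C(=O)N4[C@H](Cc5ccccc5)COC4=O)cc1OC | intermediate
14 | [(1R,2S)-1-(3,4-dimethoxyphenyl)-6,7,8-trimethoxy-1,2-dihydronaphthalene-2,3-diyl]dimethanol (1,2-trans) | COc1ccc([C@@H]2c3c(cc(OC)c(OC)c3OC)C=C(CO)[C@H]2CO)cc1OC | target

Total step count: 5. Longest linear sequence: 5 steps (1 → 4 → 7 → 11 → 13 → 14).

Steps most likely to fail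

Step 4 (key step). Loss of the C2 proton from cation 12 (E1) would give the bis(arylidene) diene and destroy the controlling stereocentre. Capture of the cation by the neighbouring ester carbonyl would divert material to a lactone. The fallback removes the acyl group from C2 before ionisation. It sets out from 11: LiBH4 (THF, 1 equiv MeOH, 0 °C) should cleave the auxiliary reductively to the diol ester methyl (2E,3S,4R)-4-(3,4-dimethoxyphenyl)-4-hydroxy-3-(hydroxymethyl)-2-(3,4,5-trimethoxybenzylidene)butanoate F1. TFA in CH2Cl2 should then lactonise the primary alcohol onto the ester and effect the same Friedel–Crafts closure to the tricyclic lactone (3aS,4R)-4-(3,4-dimethoxyphenyl)-5,6,7-trimethoxy-3a,4-dihydronaphtho[2,3-c]furan-1(3H)-one F2, the familiar α-arylidene-β-(hydroxybenzyl)butyrolactone cyclisation. LiAlH4 (THF, 0 °C) reduces F2 to the diol, and the fallback comes back to the route at 14.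

Step 3. The addition may be reversible with the electron-rich aldehyde (retro-aldol), the cross-conjugated dienolate may react through its γ-carbon, or the aldolate may lactonise onto the neighbouring ester; each would erode the control of C2. The fallback gives up the auxiliary and relies on resolution. It sets out from 4: esterification (MeOH, cat. H2SO4) gives dimethyl (2E)-2-(3,4,5-trimethoxybenzylidene)butanedioate F3. A second Stobbe condensation with 8 (NaOMe, MeOH, reflux) gives the bis(arylidene) half-ester (2E,3E)-4-(3,4-dimethoxyphenyl)-3-(methoxycarbonyl)-2-(3,4,5-trimethoxybenzylidene)but-3-enoic acid F4. Triflic acid in CH2Cl2 (acid-catalysed cyclisation of dibenzylidenesuccinates) should cyclise F4 to racemic trans-1-(3,4-dimethoxyphenyl)-6,7,8-trimethoxy-2-(methoxycarbonyl)-1,2-dihydronaphthalene-3-carboxylic acid F5. The better cation-stabilising 3,4-dimethoxyphenyl ring and the more nucleophilic trimethoxyphenyl ring should direct the regiochemistry. Resolution of F5 through a diastereomeric salt with a chiral amine such as (R)-1-phenylethylamine (or by preparative HPLC on a chiral phase, configuration assigned by X-ray analysis of the salt) provides (1R,2S)-1-(3,4-dimethoxyphenyl)-6,7,8-trimethoxy-2-(methoxycarbonyl)-1,2-dihydronaphthalene-3-carboxylic acid F6. LiAlH4 reduces acid and ester of F6, and the fallback comes back to the route at 14.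

Step 5. Conjugate hydride delivery to the aryl-conjugated ester or hydroalumination of the resulting cinnamyl-type alkoxide would over-reduce the alkene. Endocyclic opening of the hindered imide and base-induced epimerisation or alkene migration at the acidic C2–H are further risks. The fallback separates auxiliary removal from reduction. It sets out from 13: methanolysis with MeOMgBr (from MeMgBr and MeOH, CH2Cl2, 0 °C) should give dimethyl (1R,2S)-1-(3,4-dimethoxyphenyl)-6,7,8-trimethoxy-1,2-dihydronaphthalene-2,3-dicarboxylate F7. DIBAL-H (CH2Cl2, −78 → 0 °C) reduces both esters of F7 by 1,2-addition, and the fallback comes back to the route at 14.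

Further compounds
F1 | step 4 | methyl (2E,3S,4R)-4-(3,4-dimethoxyphenyl)-4-hydroxy-3-(hydroxymethyl)-2-(3,4,5-trimethoxybenzylidene)butanoate | COc1ccc(cc1OC)[C@H](O)[C@H](CO)/C(C(=O)OC)=C\c2cc(OC)c(OC)c(OC)c2
F2 | step 4 | (3aS,4R)-4-(3,4-dimethoxyphenyl)-5,6,7-trimethoxy-3a,4-dihydronaphtho[2,3-c]furan-1(3H)-one | COc1ccc([C@@H]2c3c(cc(OC)c(OC)c3OC)C=C4C(=O)OC[C@@H]24)cc1OC
F3 | step 3 | dimethyl (2E)-2-(3,4,5-trimethoxybenzylidene)butanedioate | COC(=O)C/C(C(=O)OC)=C\c1cc(OC)c(OC)c(OC)c1
F4 | step 3 | (2E,3E)-4-(3,4-dimethoxyphenyl)-3-(methoxycarbonyl)-2-(3,4,5-trimethoxybenzylidene)but-3-enoic acid | COc1cc(/C=C(C(=O)O)\C(C(=O)OC)=C/c2ccc(OC)c(OC)c2)cc(OC)c1OC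
F5 | step 3 | racemic trans-1-(3,4-dimethoxyphenyl)-6,7,8-trimethoxy-2-(methoxycarbonyl)-1,2-dihydronaphthalene-3-carboxylic acid (1:1 mixture of the (1R,2S) and (1S,2R) forms) | COc1ccc([C@@H]2c3c(cc(OC)c(OC)c3OC)C=C(C(=O)O)[C@H]2C(=O)OC)cc1OC.COc1ccc([C@H]2c3c(cc(OC)c(OC)c3OC)C=C(C(=O)O)[C@@H]2C(=O)OC)cc1OC
F6 | step 3 | (1R,2S)-1-(3,4-dimethoxyphenyl)-6,7,8-trimethoxy-2-(methoxycarbonyl)-1,2-dihydronaphthalene-3-carboxylic acid | COc1ccc([C@@H]2c3c(cc(OC)c(OC)c3OC)C=C(C(=O)O)[C@H]2C(=O)OC)cc1OC
F7 | step 5 | dimethyl (1R,2S)-1-(3,4-dimethoxyphenyl)-6,7,8-trimethoxy-1,2-dihydronaphthalene-2,3-dicarboxylate | COc1ccc([C@@H]2c3c(cc(OC)c(OC)c3OC)C=C(C(=O)OC)[C@H]2C(=O)OC)cc1OC
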